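**Retrosynthetic overview**
1. The target is reached from its 5-O-benzyl ether by hydrogenolysis; rings A and C are carried throughout as a 5-benzyloxy-7-methoxychromone.
2. Ring B is made last. Its C6'–C1' bond comes from a Stille coupling of racemic 4-chloro-2,3-dimethoxycyclobutenone with a chromone-bound α-stannyl β-methoxy enol ether, and its C2'–C3' bond from 4π opening and 6π closure of the resulting dienylketene.
3. The feature used is that ring B carries four contiguous oxygens on C2'–C5' with only the inner C3' oxygen free. The ketene carbonyl becomes exactly that C3' phenol, the squarate methoxy groups become C4'- and C5'-OMe, the enol ether gives C2'-OMe, and C6' stays CH.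
4. The stannane comes from the alkenyl bromide, the enol ether and the chromone-2-carbaldehyde, which is made by Claisen condensation of mono-benzylated 2,6-dihydroxy-4-methoxyacetophenone with ethyl diethoxyacetate and cyclodehydration (ring C closes here).
5. The chloride comes from dimethyl squarate by hydride reduction and chlorination. Ring order: A (bought), C (step 3), B (step 9).

Key step: step 9

Remark: bromination–dehydrobromination of a β-methoxyvinyl group conjugated to a carbonyl system is taken to give the isomer with methoxy and halogen cis (as it does for 3-methoxyacrylates), so the bromide and the stannane are drawn as Z isomers and the enol ether before them is carried as an E/Z mixture; this geometry is erased when ring B aromatises.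

**Route**

Step 1
Reactants: 1 2,6-dihydroxy-4-methoxyacetophenone
Product: 2 1-[2-(benzyloxy)-6-hydroxy-4-methoxyphenyl]ethan-1-one
Conditions: BnBr (1.05 equiv), K2CO3, acetone, 56 °C
Reagents that add atoms: benzyl bromide, BrCc1ccccc1
Why: Williamson ether synthesis on a symmetrical ketone in which, once one hydroxyl is benzylated, the other is held in a strong hydrogen bond to the acetyl carbonyl and is alkylated far more slowly, so one equivalent of benzyl bromide should stop at the mono-ether.

Step 2
Reactants: 2 1-[2-(benzyloxy)-6-hydroxy-4-methoxyphenyl]ethan-1-one; 3 ethyl diethoxyacetate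
Product: 4 1-[2-(benzyloxy)-6-hydroxy-4-methoxyphenyl]-4,4-diethoxybutane-1,3-dione
Conditions: NaH (3 equiv), THF, 65 °C; then AcOH, 0 °C
Reagents that add atoms: none
Why: Crossed Claisen condensation in which the phenoxide–enolate dianion of 2 is acylated on carbon by the poorly enolisable ester 3 and the product is held as its stable diketonate until the acidic quench.

Step 3
Reactants: 4 1-[2-(benzyloxy)-6-hydroxy-4-methoxyphenyl]-4,4-diethoxybutane-1,3-dione
Product: 6 5-(benzyloxy)-7-methoxy-4-oxo-4H-chromene-2-carbaldehyde, via diethyl acetal 5 (not isolated)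
Conditions: TsOH·H2O (catalytic), toluene, 80 °C; then 2 M HCl, THF, 40 °C
Reagents that add atoms: water, O
Why: Acid-catalysed cyclodehydration of the 2-hydroxyaryl 1,3-diketone (the phenol adds to the side-chain ketone and water is lost) closes the pyranone ring C, and dilute aqueous acid then hydrolyses the diethyl acetal under conditions mild enough to leave the aryl benzyl ether intact.

Step 4
Reactants: 6 5-(benzyloxy)-7-methoxy-4-oxo-4H-chromene-2-carbaldehyde; 7 (methoxymethyl)triphenylphosphonium chloride
Product: 8 5-(benzyloxy)-7-methoxy-2-(2-methoxyvinyl)-4H-chromen-4-one (E/Z mixture)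
Conditions: 7, KOtBu, THF, 0 °C; then 6, −78 to 0 °C
Reagents that add atoms: none
Why: Wittig reaction of the non-enolisable, highly electrophilic aldehyde with (methoxymethylene)triphenylphosphorane gives the enol ether, and the E/Z mixture is acceptable because the next step resets the alkene geometry.

Step 5
Reactants: 8 5-(benzyloxy)-7-methoxy-2-(2-methoxyvinyl)-4H-chromen-4-one (E/Z mixture)
Product: 10 5-(benzyloxy)-2-[(Z)-1-bromo-2-methoxyvinyl]-7-methoxy-4H-chromen-4-one, via dibromide 9 (not isolated)
Conditions: Br2 (1.0 equiv), CH2Cl2, −78 °C; then Et3N, −78 to 20 °C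
Reagents that add atoms: bromine, BrBr
Why: Electrophilic addition of bromine to the enol ether, the most nucleophilic alkene of 8, followed by amine-induced dehydrobromination of E1cB type (loss of the acidified C–H next to the chromone and of the labile α-bromo ether bromide) should give the α-bromo enol ether with methoxy and bromine cis from either isomer of 8, by analogy with the same sequence on 3-methoxyacrylates.

Step 6
Reactants: 10 5-(benzyloxy)-2-[(Z)-1-bromo-2-methoxyvinyl]-7-methoxy-4H-chromen-4-one; 11 hexabutylditin
Product: 12 5-(benzyloxy)-7-methoxy-2-[(Z)-2-methoxy-1-(tributylstannyl)vinyl]-4H-chromen-4-one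
Conditions: Pd(PPh3)4 (5 mol%), toluene, 100 °C
Reagents that add atoms: none
Why: Palladium-catalysed stannylation of an alkenyl bromide with a distannane (oxidative addition, tin-to-palladium transfer, reductive elimination) replaces bromine by tributyltin with retention of geometry under neutral conditions that spare the chromone, which a halogen–lithium exchange would not.

Step 7
Reactants: 13 dimethyl squarate
Product: 14 4-hydroxy-2,3-dimethoxycyclobut-2-en-1-one (racemic)
Conditions: LiAlH(OtBu)3 (1.05 equiv), THF, −78 °C; then saturated aqueous NH4Cl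
Reagents that add atoms: none
Why: Chemoselective 1,2-reduction of one of the two equivalent ketone carbonyls by the bulky, mild hydride at low temperature should stop at the hydroxycyclobutenone, whose new stereocentre forms as a racemate and is destroyed later.

Step 8
Reactants: 14 4-hydroxy-2,3-dimethoxycyclobut-2-en-1-one (racemic)
Product: 15 4-chloro-2,3-dimethoxycyclobut-2-en-1-one (racemic)
Conditions: PPh3, CCl4, CH2Cl2, 0 to 20 °C
Reagents that add atoms: carbon tetrachloride, ClC(Cl)(Cl)Cl
Why: Appel reaction in which the alkoxyphosphonium salt is displaced by chloride under neutral, acid-free conditions, which should avoid the acid-triggered collapse of 14 to a cyclobutenedione, and the racemic chloride is used at once.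

Step 9
Reactants: 12 5-(benzyloxy)-7-methoxy-2-[(Z)-2-methoxy-1-(tributylstannyl)vinyl]-4H-chromen-4-one; 15 4-chloro-2,3-dimethoxycyclobut-2-en-1-one (racemic)
Product: 19 5-benzyloxy-3'-hydroxy-7,2',4',5'-tetramethoxyflavone, via alkenylcyclobutenone 16 (not isolated), via dienylketene 17 (not isolated), via cyclohexadienone 18 (not isolated)
Conditions: PdCl2(PhCN)2 (5 mol%), tri(2-furyl)phosphine (10 mol%), CuI (10 mol%), 1,4-dioxane, 50 °C; then 100 °C
Reagents that add atoms: none
Why: Zerovalent palladium, generated from PdCl2(PhCN)2 and tri(2-furyl)phosphine, inserts into the allylic C4–Cl bond of 15, the alkenyl group of 12 is transferred from tin (assisted by CuI, which also disfavours cine substitution) and reductive elimination at C4 forms the C6'–C1' bond of 16 with retention of alkene geometry, which is the known Stille coupling of 4-chlorocyclobutenones with alkenylstannanes. At 100 °C 16 undergoes thermal conrotatory 4π ring opening to dienylketene 17, whose ketene carbon (future C3') bonds to the methoxy-bearing enol ether carbon (future C2') in a thermal disrotatory 6π electrocyclisation that closes the six-membered carbocyclic ring B as dienone 18, and enolisation gives phenol 19, which is the known cyclobutenone-to-phenol benzannulation. No stereocentre persists, since C4 of 16 and the CH(OMe) carbon of 18 both end as aromatic carbons. The step needs (a) bond formation at C4 and not at C2 of the oxocyclobutenyl–palladium intermediate, favoured because C4 is the unsubstituted terminus and coupling there keeps the conjugated vinylogous ester, and (b) inward rotation of the alkenyl group in the ring opening, secured because the opening is reversible and only the inward ketene is drained by cyclisation. The methoxy group of 12 lies cis to tin (the arrangement in which a β-alkoxyvinyl metal species does not lose alkoxide by anti elimination) and therefore points into the closing triene, which should be tolerated because the ketene terminus is sp-hybridised and carries no inward substituent to clash with it. The squarate methoxy groups become 4'- and 5'-OMe, the enol ether supplies 2'-OMe and the ketene oxygen becomes the only free hydroxyl of ring B, so no protecting group or selective demethylation is needed there.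

Step 10
Reactants: 19 5-benzyloxy-3'-hydroxy-7,2',4',5'-tetramethoxyflavone
Product: 20 5,3'-dihydroxy-7,2',4',5'-tetramethoxyflavone
Conditions: H2 (1 atm), 10% Pd/C, EtOAc–MeOH, 20 °C
Reagents that add atoms: none
Why: Catalytic hydrogenolysis of the aryl benzyl ether frees the chelated 5-hydroxyl while the methyl ethers and the conjugated pyranone double bond should not be reduced under these mild conditions.

**Compound list**
1 | 2,6-dihydroxy-4-methoxyacetophenone | COc1cc(O)c(C(C)=O)c(O)c1 | starting material
2 | 1-[2-(benzyloxy)-6-hydroxy-4-methoxyphenyl]ethan-1-one | COc1cc(O)c(C(C)=O)c(OCc2ccccc2)c1 | intermediate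
3 | ethyl diethoxyacetate | CCOC(OCC)C(=O)OCC | starting material
4 | 1-[2-(benzyloxy)-6-hydroxy-4-methoxyphenyl]-4,4-diethoxybutane-1,3-dione | CCOC(OCC)C(=O)CC(=O)c1c(O)cc(OC)cc1OCc1ccccc1 | intermediate
5 | 5-(benzyloxy)-2-(diethoxymethyl)-7-methoxy-4H-chromen-4-one | CCOC(OCC)c1cc(=O)c2c(OCc3ccccc3)cc(OC)cc2o1 | intermediate
6 | 5-(benzyloxy)-7-methoxy-4-oxo-4H-chromene-2-carbaldehyde | O=Cc1cc(=O)c2c(OCc3ccccc3)cc(OC)cc2o1 | intermediate
7 | (methoxymethyl)triphenylphosphonium chloride | COC[P+](c1ccccc1)(c1ccccc1)c1ccccc1.[Cl-] | starting material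
8 | 5-(benzyloxy)-7-methoxy-2-(2-methoxyvinyl)-4H-chromen-4-one (E/Z mixture, geometry not specified) | COC=Cc1cc(=O)c2c(OCc3ccccc3)cc(OC)cc2o1 | intermediate
9 | 5-(benzyloxy)-2-(1,2-dibromo-2-methoxyethyl)-7-methoxy-4H-chromen-4-one (racemic diastereomer mixture) | COC(Br)C(Br)c1cc(=O)c2c(OCc3ccccc3)cc(OC)cc2o1 | intermediate
10 | 5-(benzyloxy)-2-[(Z)-1-bromo-2-methoxyvinyl]-7-methoxy-4H-chromen-4-one | CO/C=C(\Br)c1cc(=O)c2c(OCc3ccccc3)cc(OC)cc2o1 | intermediate
11 | hexabutylditin | CCCC[Sn](CCCC)(CCCC)[Sn](CCCC)(CCCC)CCCC | starting material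
12 | 5-(benzyloxy)-7-methoxy-2-[(Z)-2-methoxy-1-(tributylstannyl)vinyl]-4H-chromen-4-one | CO/C=C(\[Sn](CCCC)(CCCC)CCCC)c1cc(=O)c2c(OCc3ccccc3)cc(OC)cc2o1 | intermediate
13 | dimethyl squarate | COC1=C(OC)C(=O)C1=O | starting material
14 | 4-hydroxy-2,3-dimethoxycyclobut-2-en-1-one (racemic) | COC1=C(OC)C(O)C1=O | intermediate
15 | 4-chloro-2,3-dimethoxycyclobut-2-en-1-one (racemic) | COC1=C(OC)C(Cl)C1=O | intermediate
16 | 5-(benzyloxy)-2-[(E)-1-(2,3-dimethoxy-4-oxocyclobut-2-en-1-yl)-2-methoxyvinyl]-7-methoxy-4H-chromen-4-one (racemic; methoxy cis to the cyclobutenyl carbon) | CO/C=C(\C1C(=O)C(OC)=C1OC)c1cc(=O)c2c(OCc3ccccc3)cc(OC)cc2o1 | intermediate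
17 | (3E,5E)-5-[5-(benzyloxy)-7-methoxy-4-oxo-4H-chromen-2-yl]-2,3,6-trimethoxyhexa-1,3,5-trien-1-one (C2 and C5 cis across C3=C4; 6-methoxy cis to C4) | O=C=C(OC)/C(OC)=C\C(=C/OC)c1cc(=O)c2c(OCc3ccccc3)cc(OC)cc2o1 | intermediate
18 | 5-(benzyloxy)-7-methoxy-2-(3,4,6-trimethoxy-5-oxocyclohexa-1,3-dien-1-yl)-4H-chromen-4-one (racemic) | COC1C(=O)C(OC)=C(OC)C=C1c1cc(=O)c2c(OCc3ccccc3)cc(OC)cc2o1 | intermediate
19 | 5-benzyloxy-3'-hydroxy-7,2',4',5'-tetramethoxyflavone | COc1cc(OCc2ccccc2)c2c(=O)cc(-c3cc(OC)c(OC)c(O)c3OC)oc2c1 | intermediate
20 | 5,3'-dihydroxy-7,2',4',5'-tetramethoxyflavone | COc1cc(O)c2c(=O)cc(-c3cc(OC)c(OC)c(O)c3OC)oc2c1 | target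

**Step count**
Total: 10 steps. Longest linear sequence: 8 steps (steps 1–6, 9 and 10).

**Steps most likely to fail**

Step 9. Tin-to-palladium transfer from the hindered, electron-poor stannane 12 may be slow, so that protodestannylation, cine substitution or decay of the labile chloride 15 outruns the coupling. The fallback sets out from 15 and 2 and comes back at 20; it builds ring B on a small ester and closes the pyranone ring last. Commercial methyl (E)-3-methoxyacrylate is brominated and dehydrobrominated (Br2, then Et3N) to methyl (Z)-2-bromo-3-methoxyacrylate F1. F1 is stannylated (11, Pd(PPh3)4) to methyl (Z)-3-methoxy-2-(tributylstannyl)acrylate F2, an α-stannyl acrylate of a type known to undergo copper-assisted Stille coupling. Coupling of F2 with 15 and thermolysis under the conditions of step 9 should give methyl 3-hydroxy-2,4,5-trimethoxybenzoate F3, which is benzylated (BnBr, K2CO3) to methyl 3-(benzyloxy)-2,4,5-trimethoxybenzoate F4. Claisen condensation of F4 with 2 (NaH, THF) gives 1-[2-(benzyloxy)-6-hydroxy-4-methoxyphenyl]-3-[3-(benzyloxy)-2,4,5-trimethoxyphenyl]propane-1,3-dione F5. Acid cyclodehydration (H2SO4, AcOH) gives 5,3'-bis(benzyloxy)-7,2',4',5'-tetramethoxyflavone F6, and hydrogenolysis as in step 10 removes both benzyl groups to reach 20.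

Step 5. Bromine may not discriminate between the enol ether carbon, C3 of the pyranone and C6/C8 of the alkoxy-rich ring A, and hydrogen bromide formed before the amine is added may cleave the enol ether. The fallback sets out from 2 and comes back at 10; it brings the bromine in on the three-carbon unit before the chromone exists. Saponification (LiOH, THF–H2O) of methyl (Z)-2-bromo-3-methoxyacrylate F1 (made as in the fallback to step 9) gives (Z)-2-bromo-3-methoxyacrylic acid F7. Steglich esterification of phenol 2 with F7 (DCC, DMAP) gives 2-acetyl-3-(benzyloxy)-5-methoxyphenyl (Z)-2-bromo-3-methoxyacrylate F8. Baker–Venkataraman rearrangement (KOtBu, THF) gives (Z)-1-[2-(benzyloxy)-6-hydroxy-4-methoxyphenyl]-4-bromo-5-methoxypent-4-ene-1,3-dione F9, and cyclodehydration (TsOH, toluene) gives 10.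

Step 8. The activated alcohol may ionise, with allylic transposition of chloride to the methoxy-bearing carbon and loss of chloromethane to a cyclobutenedione, or the chloride may hydrolyse during removal of the phosphine oxide. The fallback sets out from 14 and comes back at 15; it separates activation from chloride delivery. Alcohol 14 is converted at −40 °C (MsCl, Et3N, CH2Cl2) into 2,3-dimethoxy-4-oxocyclobut-2-en-1-yl methanesulfonate F10, and the sulfonate is displaced by LiCl in acetone at −20 to 0 °C in an SN2 reaction; the crude chloride is taken directly into step 9.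

**Further compounds**
F1 | step 9 | methyl (Z)-2-bromo-3-methoxyacrylate | CO/C=C(\Br)C(=O)OC
F2 | step 9 | methyl (Z)-3-methoxy-2-(tributylstannyl)acrylate | CO/C=C(\[Sn](CCCC)(CCCC)CCCC)C(=O)OC
F3 | step 9 | methyl 3-hydroxy-2,4,5-trimethoxybenzoate | COC(=O)c1cc(OC)c(OC)c(O)c1OC
F4 | step 9 | methyl 3-(benzyloxy)-2,4,5-trimethoxybenzoate | COC(=O)c1cc(OC)c(OC)c(OCc2ccccc2)c1OC
F5 | step 9 | 1-[2-(benzyloxy)-6-hydroxy-4-methoxyphenyl]-3-[3-(benzyloxy)-2,4,5-trimethoxyphenyl]propane-1,3-dione | COc1cc(O)c(C(=O)CC(=O)c2cc(OC)c(OC)c(OCc3ccccc3)c2OC)c(OCc2ccccc2)c1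
F6 | step 9 | 5,3'-bis(benzyloxy)-7,2',4',5'-tetramethoxyflavone | COc1cc(OCc2ccccc2)c2c(=O)cc(-c3cc(OC)c(OC)c(OCc4ccccc4)c3OC)oc2c1
F7 | step 5 | (Z)-2-bromo-3-methoxyacrylic acid | CO/C=C(\Br)C(=O)O
F8 | step 5 | 2-acetyl-3-(benzyloxy)-5-methoxyphenyl (Z)-2-bromo-3-methoxyacrylate | CO/C=C(\Br)C(=O)Oc1cc(OC)cc(OCc2ccccc2)c1C(C)=O
F9 | step 5 | (Z)-1-[2-(benzyloxy)-6-hydroxy-4-methoxyphenyl]-4-bromo-5-methoxypent-4-ene-1,3-dione | CO/C=C(\Br)C(=O)CC(=O)c1c(O)cc(OC)cc1OCc1ccccc1
F10 | step 8 | 2,3-dimethoxy-4-oxocyclobut-2-en-1-yl methanesulfonate (racemic) | COC1=C(OC)C(OS(C)(=O)=O)C1=O
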